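The tetrahydrooxepine ring is traced back to a cyclohexanone, and everything rests on this. C7, the only stereocentre, sits in the seven-membered ring between O1 and C6 and carries the carboxyl group and the C8–C9 arm. It therefore equals the α-quaternary carbon of a 2-oxocyclohexanecarboxylate whose ketone carbon is the later C2. A single Baeyer–Villiger oxygen insertion forges C7–O1, expands the carbocycle to the seven-membered lactone and passes the configuration on with retention. Its substrate is the (S)-α-allyl β-keto tert-butyl ester, made by asymmetric allylation. The lactone carbonyl afterwards guides C3=C4 and a C3 bromide into place before it is reduced to C2H2. Side chain and aryl ketone arrive convergently.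

Key step: step 2

**Remarks**
- **Atom labels in the Why lines:** ring O1, C2 (OCH2), C3 (side-chain carbon), C4 (=CH), C5, C6, C7 (quaternary); arm C8 (CH2), C9 (C=O). Systematic names count the ring from the other side, so C7 is position 2 there.
- **Assumption:** the (R,R) antipode of the diphosphine ligand is taken to give the (S)-allylation product. If correlation shows the opposite sense, the equally available (S,S) ligand is used.
- **Configuration:** C7 of the target is R. The keto ester is S and the lactone is R at unchanged geometry, because oxygen takes the top CIP rank that the ester carbon held before. Both acyclic alkenes are E.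
- **tert-Butyl ester:** it stays as spectator because its bulk blocks Dieckmann attack, hydride, lactonisation by the C9 oxygen and Grignard attack. Its sensitivity to Lewis acid is met by a tempered, substoichiometric tin catalyst and by low temperature.
- **Allyl alkene:** it is homoallylic to O1 and is cleaved before any oxocarbenium ion is generated.
- **After C9 becomes a carbonyl group:** O1 is then a β-leaving group, so only neutral or acidic conditions are used.
- **Side-chain allylic oxygen:** it is introduced at the stage of the simple bromide.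

**Step 1**
Reactants: 1 tert-butyl 2-oxocyclohexane-1-carboxylate; 2 allyl acetate
Product: 3 tert-butyl (S)-1-allyl-2-oxocyclohexane-1-carboxylate
Conditions: Pd2(dba)3·CHCl3 (2.5 mol %), (R,R)-DACH-phenyl ligand N,N'-[(1R,2R)-cyclohexane-1,2-diyl]bis[2-(diphenylphosphino)benzamide] (6 mol %), 1,1,3,3-tetramethylguanidine (1.2 equiv), toluene, 0 °C
Reagents that add atoms: none
Why: Tsuji–Trost asymmetric allylic alkylation, in which the stabilised β-keto ester enolate attacks the π-allyl palladium complex from outside the metal and the chiral pocket of the diphosphine selects the enolate face, which sets the quaternary centre as S.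

**Step 2**
Reactants: 3 tert-butyl (S)-1-allyl-2-oxocyclohexane-1-carboxylate
Product: 5 tert-butyl (R)-2-allyl-7-oxooxepane-2-carboxylate, via Criegee adduct 4 (not isolated)
Conditions: Me3SiOOSiMe3 (2.5 equiv), SnCl4 (20 mol %), trans-N,N'-ditosylcyclohexane-1,2-diamine (20 mol %), 4 Å molecular sieves, CH2Cl2, −20 °C to rt
Reagents that add atoms: bis(trimethylsilyl) peroxide, C[Si](C)(C)OO[Si](C)(C)C
Why: The tin-activated ketone (the later C2) takes up the silyl peroxide to give perketal 4, and the C2–C7 bond that lies antiperiplanar to the O–O bond shifts to the inner peroxide oxygen while the outer Me3SiO group departs and ends as hexamethyldisiloxane. This is the Baeyer–Villiger oxidation in its bis(silyl) peroxide/Lewis acid variant, a reaction type established for α,α-disubstituted β-keto esters and for ketones that carry alkenes. No ring is closed by cyclisation: the seven-membered lactone arises from the cyclohexanone by one-atom ring enlargement through the 1,2-shift that creates the C7–O1 bond. No stereocentre is newly created either: the migrating carbon stays bonded through the same face, so the configuration set in step 1 is carried over with retention, and the label changes from S to R only because oxygen now outranks the ester carbon. The step needs migration of C7 instead of the C3 methylene, which is favoured both by the full substitution of C7 (better support of the electron-poor transition state in spite of the ester) and by the lower crowding of the conformer with O–O anti to the bulkier carbon. It also needs the allyl alkene and the tert-butyl ester to survive, which is secured by a peroxide that transfers no oxygen to unactivated alkenes and by tin that is used substoichiometrically and tempered by the bis-sulfonamide ligand and the molecular sieves.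

**Step 3**
Reactants: 5 tert-butyl (R)-2-allyl-7-oxooxepane-2-carboxylate
Product: 7 tert-butyl (R)-2-(2-hydroxyethyl)-7-oxooxepane-2-carboxylate, via ozonide 6 (not isolated)
Conditions: O3, CH2Cl2, −78 °C; then NaBH4, MeOH, −78 to 0 °C
Reagents that add atoms: ozone, [O-][O+]=O
Why: Ozonolysis with reductive work-up removes the terminal carbon so that only C8–C9 remain, takes away the alkene that would enter a Prins cyclisation in step 8, and uses borohydride cold enough to spare the lactone and the tert-butyl ester.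

**Step 4**
Reactants: 7 tert-butyl (R)-2-(2-hydroxyethyl)-7-oxooxepane-2-carboxylate
Product: 8 tert-butyl (R)-2-{2-[(tert-butyldimethylsilyl)oxy]ethyl}-7-oxooxepane-2-carboxylate
Conditions: TBSCl, imidazole, CH2Cl2, 0 °C to rt
Reagents that add atoms: tert-butyldimethylsilyl chloride, CC(C)(C)[Si](C)(C)Cl
Why: Silyl ether formation at the unhindered primary alcohol masks the C9 oxygen against base, hydride and Lewis acid in steps 5–8 and prevents its lactonisation onto the C7 ester.

**Step 5**
Reactants: 8 tert-butyl (R)-2-{2-[(tert-butyldimethylsilyl)oxy]ethyl}-7-oxooxepane-2-carboxylate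
Product: 10 tert-butyl (R)-2-{2-[(tert-butyldimethylsilyl)oxy]ethyl}-7-oxo-2,3,4,7-tetrahydrooxepine-2-carboxylate, via selenide 9 (not isolated)
Conditions: LiN(i-Pr)2 (1.15 equiv), THF, −78 °C; PhSeBr, −78 °C; then AcOH, 30% H2O2, 0 °C to rt
Reagents that add atoms: none
Why: α-Selenenylation followed by selenoxide syn-elimination works here because C3 is the only acidic position, the bulky tert-butyl ester resists Dieckmann attack at −78 °C, and the selenoxide can eliminate only towards C4, which gives the ring cis-enoate.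

**Step 6**
Reactants: 10 tert-butyl (R)-2-{2-[(tert-butyldimethylsilyl)oxy]ethyl}-7-oxo-2,3,4,7-tetrahydrooxepine-2-carboxylate
Product: 12 tert-butyl (R)-6-bromo-2-{2-[(tert-butyldimethylsilyl)oxy]ethyl}-7-oxo-2,3,4,7-tetrahydrooxepine-2-carboxylate, via dibromide 11 (not isolated)
Conditions: Br2 (1.1 equiv), CH2Cl2, 0 °C to rt, dark; then Et3N, 0 °C to rt
Reagents that add atoms: bromine, BrBr
Why: In this bromination–dehydrobromination of an α,β-unsaturated lactone, anti addition to the only alkene present is followed by amine-induced loss of the acidic C3–H together with the C4 bromide, which leaves bromine on C3.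

**Step 7**
Reactants: 12 tert-butyl (R)-6-bromo-2-{2-[(tert-butyldimethylsilyl)oxy]ethyl}-7-oxo-2,3,4,7-tetrahydrooxepine-2-carboxylate
Product: 14 tert-butyl (2R)-7-acetoxy-6-bromo-2-{2-[(tert-butyldimethylsilyl)oxy]ethyl}-2,3,4,7-tetrahydrooxepine-2-carboxylate (both acetal epimers), via aluminium hemiacetal 13 (not isolated)
Conditions: i-Bu2AlH (1.2 equiv), CH2Cl2, −78 °C; then pyridine, DMAP, Ac2O, −78 to −20 °C
Reagents that add atoms: acetic anhydride, CC(=O)OC(C)=O
Why: In this reductive acetylation of a lactone the tetrahedral aluminium alkoxide is stable at −78 °C and is acylated in its ring form, which avoids the free seven-membered lactol that would open to the hydroxy enal, while the neopentyl-type tert-butyl ester is too hindered to compete for the hydride.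

**Step 8**
Reactants: 14 tert-butyl (2R)-7-acetoxy-6-bromo-2-{2-[(tert-butyldimethylsilyl)oxy]ethyl}-2,3,4,7-tetrahydrooxepine-2-carboxylate
Product: 16 tert-butyl (R)-6-bromo-2-{2-[(tert-butyldimethylsilyl)oxy]ethyl}-2,3,4,7-tetrahydrooxepine-2-carboxylate, via oxocarbenium ion 15 (not isolated)
Conditions: Et3SiH (8 equiv), BF3·OEt2 (2 equiv), CH2Cl2, −78 to −40 °C
Reagents that add atoms: none
Why: In this ionic hydrogenation of an α-acetoxy ether BF3 ionises the acetate to the allyl-stabilised cation 15 and the silane delivers hydride to C2, the carbon next to oxygen, as in Ferrier-type reductions, so that C3=C4 stays in place, no π-nucleophile is left to intercept the cation, and the low temperature protects the tert-butyl ester and the silyl ether.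

**Step 9**
Reactants: 16 tert-butyl (R)-6-bromo-2-{2-[(tert-butyldimethylsilyl)oxy]ethyl}-2,3,4,7-tetrahydrooxepine-2-carboxylate
Product: 17 tert-butyl (R)-6-bromo-2-(2-hydroxyethyl)-2,3,4,7-tetrahydrooxepine-2-carboxylate
Conditions: HF·pyridine, pyridine, THF, 0 °C to rt
Reagents that add atoms: none
Why: Fluoride-induced desilylation in a weakly acidic medium frees the primary alcohol without forming an alkoxide that could lactonise onto the tert-butyl ester.

**Step 10**
Reactants: 17 tert-butyl (R)-6-bromo-2-(2-hydroxyethyl)-2,3,4,7-tetrahydrooxepine-2-carboxylate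
Product: 18 tert-butyl (R)-6-bromo-2-(2-oxoethyl)-2,3,4,7-tetrahydrooxepine-2-carboxylate
Conditions: Dess–Martin periodinane (1.3 equiv), CH2Cl2, 0 °C to rt
Reagents that add atoms: none
Why: The Dess–Martin oxidation is neutral to weakly acidic, so the β-alkoxy aldehyde forms without enolisation and without retro-oxa-Michael opening of the C7–O1 bond.

**Step 11**
Reactants: 19 2-bromobenzene-1,4-diol
Product: 20 2-bromo-1,4-bis(methoxymethoxy)benzene
Conditions: MOMCl (3 equiv), i-Pr2NEt (4 equiv), CH2Cl2, 0 °C to rt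
Reagents that add atoms: chloromethyl methyl ether, COCCl
Why: O-Alkylation of both phenols gives acetal ethers that tolerate magnesium and zinc organometallics and fall in acid together with the tert-butyl ester.

**Step 12**
Reactants: 20 2-bromo-1,4-bis(methoxymethoxy)benzene; 18 tert-butyl (R)-6-bromo-2-(2-oxoethyl)-2,3,4,7-tetrahydrooxepine-2-carboxylate
Product: 22 tert-butyl (2R)-2-{2-[2,5-bis(methoxymethoxy)phenyl]-2-hydroxyethyl}-6-bromo-2,3,4,7-tetrahydrooxepine-2-carboxylate (both carbinol epimers), via aryl Grignard reagent 21 (not isolated)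
Conditions: 20, Mg turnings, THF, 40 °C; then 18, THF, −78 °C; aq NH4Cl at −78 °C
Reagents that add atoms: none
Why: In this Grignard addition the aryl magnesium bromide is much less basic than the lithium analogue and attacks only the aldehyde at −78 °C, the hindered ester and the vinyl bromide being inert, and the C9 carbinol centre, formed without control, is erased in step 13.

**Step 13**
Reactants: 22 tert-butyl (2R)-2-{2-[2,5-bis(methoxymethoxy)phenyl]-2-hydroxyethyl}-6-bromo-2,3,4,7-tetrahydrooxepine-2-carboxylate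
Product: 23 tert-butyl (R)-2-{2-[2,5-bis(methoxymethoxy)phenyl]-2-oxoethyl}-6-bromo-2,3,4,7-tetrahydrooxepine-2-carboxylate
Conditions: Dess–Martin periodinane (1.3 equiv), CH2Cl2, 0 °C to rt
Reagents that add atoms: none
Why: Dess–Martin oxidation of the benzylic alcohol removes the C9 stereocentre and gives the aryl ketone under non-basic conditions that leave C7–O1 intact.

**Step 14**
Reactants: 24 5-bromo-2-methylpent-2-ene
Product: 25 (E)-5-bromo-2-methylpent-2-en-1-ol
Conditions: SeO2 (0.3 equiv), t-BuOOH (5.5 M in decane, 2.5 equiv), CH2Cl2, 0 °C to rt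
Reagents that add atoms: selenium dioxide, O=[Se]=O (catalytic oxygen carrier); tert-butyl hydroperoxide, CC(C)(C)OO (terminal oxygen source)
Why: The Riley allylic oxidation proceeds by an ene reaction and a [2,3]-sigmatropic shift, a sequence known to hydroxylate gem-dimethyl trisubstituted alkenes to the E-allylic alcohol, which fixes the side-chain geometry on a cheap intermediate.

**Step 15**
Reactants: 25 (E)-5-bromo-2-methylpent-2-en-1-ol; 26 (E)-4-hydroxycinnamic acid (p-coumaric acid)
Product: 27 (E)-5-bromo-2-methylpent-2-en-1-yl (E)-3-(4-hydroxyphenyl)acrylate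
Conditions: PPh3, DIAD, THF, 0 °C to rt
Reagents that add atoms: none
Why: The Mitsunobu esterification activates the alcohol and not the acid, so the carboxyl group, far more acidic than the phenol, is the only nucleophile, and direct displacement at the primary allylic carbon leaves both E alkenes untouched.

**Step 16**
Reactants: 27 (E)-5-bromo-2-methylpent-2-en-1-yl (E)-3-(4-hydroxyphenyl)acrylate
Product: 28 (E)-5-bromo-2-methylpent-2-en-1-yl (E)-3-[4-(methoxymethoxy)phenyl]acrylate
Conditions: MOMCl (1.5 equiv), i-Pr2NEt (2 equiv), CH2Cl2, 0 °C to rt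
Reagents that add atoms: chloromethyl methyl ether, COCCl
Why: MOM ether formation removes the acidic phenol proton that would destroy the zinc reagent of step 18 and matches the other acid-labile groups.

**Step 17**
Reactants: 28 (E)-5-bromo-2-methylpent-2-en-1-yl (E)-3-[4-(methoxymethoxy)phenyl]acrylate
Product: 29 (E)-5-iodo-2-methylpent-2-en-1-yl (E)-3-[4-(methoxymethoxy)phenyl]acrylate
Conditions: NaI (4 equiv), acetone, reflux
Reagents that add atoms: sodium iodide, [Na+].[I-]
Why: The Finkelstein exchange, driven by precipitation of NaBr, supplies the primary iodide that inserts zinc near room temperature.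

**Step 18**
Reactants: 29 (E)-5-iodo-2-methylpent-2-en-1-yl (E)-3-[4-(methoxymethoxy)phenyl]acrylate; 23 tert-butyl (R)-2-{2-[2,5-bis(methoxymethoxy)phenyl]-2-oxoethyl}-6-bromo-2,3,4,7-tetrahydrooxepine-2-carboxylate
Product: 31 tert-butyl (R)-2-{2-[2,5-bis(methoxymethoxy)phenyl]-2-oxoethyl}-6-[(3E)-5-({(2E)-3-[4-(methoxymethoxy)phenyl]prop-2-enoyl}oxy)-4-methylpent-3-en-1-yl]-2,3,4,7-tetrahydrooxepine-2-carboxylate, via alkylzinc iodide 30 (not isolated)
Conditions: 29 (1.5 equiv), Zn dust, LiCl, Me3SiCl (cat.), THF, 30 °C; then 23, Pd(OAc)2 (3 mol %), SPhos (6 mol %), THF, rt to 40 °C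
Reagents that add atoms: none
Why: In this Negishi sp3–sp2 coupling the alkylzinc iodide tolerates ester, enoate and enolisable ketone, zerovalent palladium on the bulky biaryl phosphine adds to the C3–Br bond faster than it ionises the hindered allylic ester and reductively eliminates faster than β-hydride loss, and the neutral medium protects the β-alkoxy ketone.

**Step 19**
Reactants: 31 tert-butyl (R)-2-{2-[2,5-bis(methoxymethoxy)phenyl]-2-oxoethyl}-6-[(3E)-5-({(2E)-3-[4-(methoxymethoxy)phenyl]prop-2-enoyl}oxy)-4-methylpent-3-en-1-yl]-2,3,4,7-tetrahydrooxepine-2-carboxylate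
Product: 32 (R)-2-[2-(2,5-dihydroxyphenyl)-2-oxoethyl]-6-[(3E)-5-{[(2E)-3-(4-hydroxyphenyl)prop-2-enoyl]oxy}-4-methylpent-3-en-1-yl]-2,3,4,7-tetrahydrooxepine-2-carboxylic acid (CNP0602535.1)
Conditions: CF3CO2H/CH2Cl2 (1:3), H2O (5 equiv), 0 °C to rt
Reagents that add atoms: none
Why: Acidolysis cleaves the tert-butyl ester and the three phenolic acetals in one operation, which should be tolerated because both trisubstituted alkenes carry an allylic oxygen that disfavours protonation, neither allylic C–O bond can ionise to a tertiary cation, and acid avoids the base-induced retro-oxa-Michael opening at C7, so the stereocentre is untouched.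

**Compound list**

| No. | Name | SMILES | Role |
|---|---|---|---|
| 1 | tert-butyl 2-oxocyclohexane-1-carboxylate | O=C1CCCCC1C(=O)OC(C)(C)C | starting material |
| 2 | allyl acetate | CC(=O)OCC=C | starting material |
| 3 | tert-butyl (S)-1-allyl-2-oxocyclohexane-1-carboxylate | C=CC[C@@]1(C(=O)OC(C)(C)C)CCCCC1=O | intermediate |
| 4 | tert-butyl (1S)-1-allyl-2-(trimethylsilyloxy)-2-(trimethylsilylperoxy)cyclohexane-1-carboxylate (Criegee adduct) | C=CC[C@@]1(C(=O)OC(C)(C)C)CCCCC1(O[Si](C)(C)C)OO[Si](C)(C)C | intermediate |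
| 5 | tert-butyl (R)-2-allyl-7-oxooxepane-2-carboxylate | C=CC[C@@]1(C(=O)OC(C)(C)C)CCCCC(=O)O1 | intermediate |
| 6 | tert-butyl (2R)-7-oxo-2-[(1,2,4-trioxolan-3-yl)methyl]oxepane-2-carboxylate (ozonide) | O1OCOC1C[C@@]2(C(=O)OC(C)(C)C)CCCCC(=O)O2 | intermediate |
| 7 | tert-butyl (R)-2-(2-hydroxyethyl)-7-oxooxepane-2-carboxylate | OCC[C@@]1(C(=O)OC(C)(C)C)CCCCC(=O)O1 | intermediate |
| 8 | tert-butyl (R)-2-{2-[(tert-butyldimethylsilyl)oxy]ethyl}-7-oxooxepane-2-carboxylate | CC(C)(C)[Si](C)(C)OCC[C@@]1(C(=O)OC(C)(C)C)CCCCC(=O)O1 | intermediate |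
| 9 | tert-butyl (2R)-2-{2-[(tert-butyldimethylsilyl)oxy]ethyl}-7-oxo-6-(phenylselanyl)oxepane-2-carboxylate (epimers at the selenium-bearing carbon) | CC(C)(C)[Si](C)(C)OCC[C@@]1(C(=O)OC(C)(C)C)CCCC([Se]c2ccccc2)C(=O)O1 | intermediate |
| 10 | tert-butyl (R)-2-{2-[(tert-butyldimethylsilyl)oxy]ethyl}-7-oxo-2,3,4,7-tetrahydrooxepine-2-carboxylate | CC(C)(C)[Si](C)(C)OCC[C@@]1(C(=O)OC(C)(C)C)CCC=CC(=O)O1 | intermediate |
| 11 | tert-butyl (2R)-5,6-dibromo-2-{2-[(tert-butyldimethylsilyl)oxy]ethyl}-7-oxooxepane-2-carboxylate (trans-dibromides) | CC(C)(C)[Si](C)(C)OCC[C@@]1(C(=O)OC(C)(C)C)CCC(Br)C(Br)C(=O)O1 | intermediate |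
| 12 | tert-butyl (R)-6-bromo-2-{2-[(tert-butyldimethylsilyl)oxy]ethyl}-7-oxo-2,3,4,7-tetrahydrooxepine-2-carboxylate | CC(C)(C)[Si](C)(C)OCC[C@@]1(C(=O)OC(C)(C)C)CCC=C(Br)C(=O)O1 | intermediate |
| 13 | tert-butyl (2R)-6-bromo-2-{2-[(tert-butyldimethylsilyl)oxy]ethyl}-7-[(diisobutylalumanyl)oxy]-2,3,4,7-tetrahydrooxepine-2-carboxylate | CC(C)(C)[Si](C)(C)OCC[C@@]1(C(=O)OC(C)(C)C)CCC=C(Br)C(O[Al](CC(C)C)CC(C)C)O1 | intermediate |
| 14 | tert-butyl (2R)-7-acetoxy-6-bromo-2-{2-[(tert-butyldimethylsilyl)oxy]ethyl}-2,3,4,7-tetrahydrooxepine-2-carboxylate (acetal epimers) | CC(C)(C)[Si](C)(C)OCC[C@@]1(C(=O)OC(C)(C)C)CCC=C(Br)C(OC(C)=O)O1 | intermediate |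
| 15 | (R)-6-bromo-2-(tert-butoxycarbonyl)-2-{2-[(tert-butyldimethylsilyl)oxy]ethyl}-3,4-dihydro-2H-oxepin-1-ium | CC(C)(C)[Si](C)(C)OCC[C@@]1(C(=O)OC(C)(C)C)CCC=C(Br)C=[O+]1 | intermediate |
| 16 | tert-butyl (R)-6-bromo-2-{2-[(tert-butyldimethylsilyl)oxy]ethyl}-2,3,4,7-tetrahydrooxepine-2-carboxylate | CC(C)(C)[Si](C)(C)OCC[C@@]1(C(=O)OC(C)(C)C)CCC=C(Br)CO1 | intermediate |
| 17 | tert-butyl (R)-6-bromo-2-(2-hydroxyethyl)-2,3,4,7-tetrahydrooxepine-2-carboxylate | OCC[C@@]1(C(=O)OC(C)(C)C)CCC=C(Br)CO1 | intermediate |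
| 18 | tert-butyl (R)-6-bromo-2-(2-oxoethyl)-2,3,4,7-tetrahydrooxepine-2-carboxylate | O=CC[C@@]1(C(=O)OC(C)(C)C)CCC=C(Br)CO1 | intermediate |
| 19 | 2-bromobenzene-1,4-diol | Oc1ccc(O)c(Br)c1 | starting material |
| 20 | 2-bromo-1,4-bis(methoxymethoxy)benzene | COCOc1ccc(OCOC)c(Br)c1 | intermediate |
| 21 | [2,5-bis(methoxymethoxy)phenyl]magnesium bromide | COCOc1ccc(OCOC)c([Mg]Br)c1 | intermediate |
| 22 | tert-butyl (2R)-2-{2-[2,5-bis(methoxymethoxy)phenyl]-2-hydroxyethyl}-6-bromo-2,3,4,7-tetrahydrooxepine-2-carboxylate (carbinol epimers) | OC(C[C@@]1(C(=O)OC(C)(C)C)CCC=C(Br)CO1)c1cc(OCOC)ccc1OCOC | intermediate |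
| 23 | tert-butyl (R)-2-{2-[2,5-bis(methoxymethoxy)phenyl]-2-oxoethyl}-6-bromo-2,3,4,7-tetrahydrooxepine-2-carboxylate | O=C(C[C@@]1(C(=O)OC(C)(C)C)CCC=C(Br)CO1)c1cc(OCOC)ccc1OCOC | intermediate |
| 24 | 5-bromo-2-methylpent-2-ene | CC(C)=CCCBr | starting material |
| 25 | (E)-5-bromo-2-methylpent-2-en-1-ol | C/C(=C\CCBr)CO | intermediate |
| 26 | (E)-4-hydroxycinnamic acid | OC(=O)/C=C/c1ccc(O)cc1 | starting material |
| 27 | (E)-5-bromo-2-methylpent-2-en-1-yl (E)-3-(4-hydroxyphenyl)acrylate | C/C(=C\CCBr)COC(=O)/C=C/c1ccc(O)cc1 | intermediate |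
| 28 | (E)-5-bromo-2-methylpent-2-en-1-yl (E)-3-[4-(methoxymethoxy)phenyl]acrylate | C/C(=C\CCBr)COC(=O)/C=C/c1ccc(OCOC)cc1 | intermediate |
| 29 | (E)-5-iodo-2-methylpent-2-en-1-yl (E)-3-[4-(methoxymethoxy)phenyl]acrylate | C/C(=C\CCI)COC(=O)/C=C/c1ccc(OCOC)cc1 | intermediate |
| 30 | [(3E)-5-({(2E)-3-[4-(methoxymethoxy)phenyl]prop-2-enoyl}oxy)-4-methylpent-3-en-1-yl]zinc iodide | C/C(=C\CC[Zn]I)COC(=O)/C=C/c1ccc(OCOC)cc1 | intermediate |
| 31 | tert-butyl (R)-2-{2-[2,5-bis(methoxymethoxy)phenyl]-2-oxoethyl}-6-[(3E)-5-({(2E)-3-[4-(methoxymethoxy)phenyl]prop-2-enoyl}oxy)-4-methylpent-3-en-1-yl]-2,3,4,7-tetrahydrooxepine-2-carboxylate | C/C(=C\CCC1=CCC[C@@](CC(=O)c2cc(OCOC)ccc2OCOC)(C(=O)OC(C)(C)C)OC1)COC(=O)/C=C/c1ccc(OCOC)cc1 | intermediate |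
| 32 | (R)-2-[2-(2,5-dihydroxyphenyl)-2-oxoethyl]-6-[(3E)-5-{[(2E)-3-(4-hydroxyphenyl)prop-2-enoyl]oxy}-4-methylpent-3-en-1-yl]-2,3,4,7-tetrahydrooxepine-2-carboxylic acid | C/C(=C\CCC1=CCC[C@@](CC(=O)c2cc(O)ccc2O)(C(=O)O)OC1)COC(=O)/C=C/c1ccc(O)cc1 | target |

Total step count: 19. Longest linear sequence: 14 steps (steps 1–10, 12, 13, 18 and 19).

**Steps most likely to fail**

**Step 2 (oxygen insertion).** The addition–migration may stall on the hindered, ester-deactivated ketone. The C3 methylene may migrate in competition. The Lewis acid may also strip the tert-butyl group, with decarboxylation following.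

The fallback sets out from 3, returns at 8 and replaces steps 2–4. The alkene is removed first, so that a strong buffered peracid can be used without any Lewis acid.
- Ozonolysis of 3 (O3, CH2Cl2, −78 °C; Me2S) gives tert-butyl (S)-2-oxo-1-(2-oxoethyl)cyclohexane-1-carboxylate F1.
- LiAlH(Ot-Bu)3 in THF at −78 °C reduces only the aldehyde to tert-butyl (S)-1-(2-hydroxyethyl)-2-oxocyclohexane-1-carboxylate F2.
- TBSCl and imidazole give tert-butyl (S)-1-{2-[(tert-butyldimethylsilyl)oxy]ethyl}-2-oxocyclohexane-1-carboxylate F3.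
- CF3CO3H, generated from urea–H2O2 and (CF3CO)2O over Na2HPO4 in CH2Cl2 at 0 °C, then effects the same 1,2-shift of the quaternary carbon with retention and gives 8.

**Step 8 (ionic reduction).** Ionisation may be sluggish, because the ring oxygen is attached to an ester-bearing carbon and the allyl unit carries bromine. At the temperature then required, the cation may be intercepted by the ester carbonyl (with loss of the tert-butyl group) or by the silyl ether oxygen.

The fallback sets out from 12, returns at 16 and replaces steps 7 and 8. It avoids the cation altogether.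
- i-Bu2AlH (3 equiv, CH2Cl2, −78 to −40 °C) reduces the lactone fully to tert-butyl (2R,5E)-6-bromo-2-{2-[(tert-butyldimethylsilyl)oxy]ethyl}-2,7-dihydroxyhept-5-enoate F4.
- Methanesulfonic anhydride and Et3N at −30 °C activate only the primary allylic hydroxyl, giving tert-butyl (2R,5E)-6-bromo-2-{2-[(tert-butyldimethylsilyl)oxy]ethyl}-2-hydroxy-7-[(methylsulfonyl)oxy]hept-5-enoate F5.
- NaH in THF at 0 °C closes the ring by intramolecular Williamson etherification to 16. The two carbon chains are held cis on the alkene, and C7 is not touched.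

**Step 18 (Negishi coupling).** Zerovalent palladium may ionise the allylic ester of the zinc reagent or of the product in competition with oxidative addition to the vinyl bromide. The functionalised zinc reagent may also decay before it couples.

The fallback sets out from 25 and 23 and returns at 32. The coupling is run with an ester-free side chain, and the coumarate is attached afterwards.
- TBSCl and imidazole convert 25 into tert-butyl{[(E)-5-bromo-2-methylpent-2-en-1-yl]oxy}dimethylsilane F6.
- NaI in acetone gives tert-butyl{[(E)-5-iodo-2-methylpent-2-en-1-yl]oxy}dimethylsilane F7.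
- Zinc dust and LiCl in THF give {(3E)-5-[(tert-butyldimethylsilyl)oxy]-4-methylpent-3-en-1-yl}zinc iodide F8.
- F8 couples with 23 under the catalyst of step 18 to give tert-butyl (R)-2-{2-[2,5-bis(methoxymethoxy)phenyl]-2-oxoethyl}-6-{(3E)-5-[(tert-butyldimethylsilyl)oxy]-4-methylpent-3-en-1-yl}-2,3,4,7-tetrahydrooxepine-2-carboxylate F9.
- HF·pyridine frees tert-butyl (R)-2-{2-[2,5-bis(methoxymethoxy)phenyl]-2-oxoethyl}-6-[(3E)-5-hydroxy-4-methylpent-3-en-1-yl]-2,3,4,7-tetrahydrooxepine-2-carboxylate F10.
- Mitsunobu esterification with unprotected 26 (PPh3, DIAD, THF) gives tert-butyl (R)-2-{2-[2,5-bis(methoxymethoxy)phenyl]-2-oxoethyl}-6-[(3E)-5-{[(2E)-3-(4-hydroxyphenyl)prop-2-enoyl]oxy}-4-methylpent-3-en-1-yl]-2,3,4,7-tetrahydrooxepine-2-carboxylate F11.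
- The conditions of step 19 convert F11 into 32.

**Further compounds**
F1 | step 2 | tert-butyl (S)-2-oxo-1-(2-oxoethyl)cyclohexane-1-carboxylate | O=CC[C@@]1(C(=O)OC(C)(C)C)CCCCC1=O
F2 | step 2 | tert-butyl (S)-1-(2-hydroxyethyl)-2-oxocyclohexane-1-carboxylate | OCC[C@@]1(C(=O)OC(C)(C)C)CCCCC1=O
F3 | step 2 | tert-butyl (S)-1-{2-[(tert-butyldimethylsilyl)oxy]ethyl}-2-oxocyclohexane-1-carboxylate | CC(C)(C)[Si](C)(C)OCC[C@@]1(C(=O)OC(C)(C)C)CCCCC1=O
F4 | step 8 | tert-butyl (2R,5E)-6-bromo-2-{2-[(tert-butyldimethylsilyl)oxy]ethyl}-2,7-dihydroxyhept-5-enoate | CC(C)(C)[Si](C)(C)OCC[C@@](O)(C(=O)OC(C)(C)C)CC/C=C(/Br)CO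
F5 | step 8 | tert-butyl (2R,5E)-6-bromo-2-{2-[(tert-butyldimethylsilyl)oxy]ethyl}-2-hydroxy-7-[(methylsulfonyl)oxy]hept-5-enoate | CC(C)(C)[Si](C)(C)OCC[C@@](O)(C(=O)OC(C)(C)C)CC/C=C(/Br)COS(C)(=O)=O
F6 | step 18 | tert-butyl{[(E)-5-bromo-2-methylpent-2-en-1-yl]oxy}dimethylsilane | C/C(=C\CCBr)CO[Si](C)(C)C(C)(C)C
F7 | step 18 | tert-butyl{[(E)-5-iodo-2-methylpent-2-en-1-yl]oxy}dimethylsilane | C/C(=C\CCI)CO[Si](C)(C)C(C)(C)C
F8 | step 18 | {(3E)-5-[(tert-butyldimethylsilyl)oxy]-4-methylpent-3-en-1-yl}zinc iodide | C/C(=C\CC[Zn]I)CO[Si](C)(C)C(C)(C)C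
F9 | step 18 | tert-butyl (R)-2-{2-[2,5-bis(methoxymethoxy)phenyl]-2-oxoethyl}-6-{(3E)-5-[(tert-butyldimethylsilyl)oxy]-4-methylpent-3-en-1-yl}-2,3,4,7-tetrahydrooxepine-2-carboxylate | C/C(=C\CCC1=CCC[C@@](CC(=O)c2cc(OCOC)ccc2OCOC)(C(=O)OC(C)(C)C)OC1)CO[Si](C)(C)C(C)(C)C
F10 | step 18 | tert-butyl (R)-2-{2-[2,5-bis(methoxymethoxy)phenyl]-2-oxoethyl}-6-[(3E)-5-hydroxy-4-methylpent-3-en-1-yl]-2,3,4,7-tetrahydrooxepine-2-carboxylate | C/C(=C\CCC1=CCC[C@@](CC(=O)c2cc(OCOC)ccc2OCOC)(C(=O)OC(C)(C)C)OC1)CO
F11 | step 18 | tert-butyl (R)-2-{2-[2,5-bis(methoxymethoxy)phenyl]-2-oxoethyl}-6-[(3E)-5-{[(2E)-3-(4-hydroxyphenyl)prop-2-enoyl]oxy}-4-methylpent-3-en-1-yl]-2,3,4,7-tetrahydrooxepine-2-carboxylate | C/C(=C\CCC1=CCC[C@@](CC(=O)c2cc(OCOC)ccc2OCOC)(C(=O)OC(C)(C)C)OC1)COC(=O)/C=C/c1ccc(O)cc1
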